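**Plan**

- Retrosynthesis: the exocyclic C3–acetyl bond is cut first, then the N1–C2 imide bond of the pyrrolidine-2,4-dione (the only ring), then the amide bond between the leucine nitrogen and the (E)-dodec-2-enoyl chain, and last the C3–C4 bond, which leads back to N-Boc-D-leucine and S-tert-butyl thioacetate.
- Forward: a Claisen condensation joins C4 to C3, the nitrogen is freed and acylated with (E)-dodec-2-enoyl chloride, silver then closes the ring at N1–C2 on the fully N-acylated chain, and C3 is acetylated last.
- Enabling feature: N1 already carries its enoyl group and sits four atoms from C2, and the C2–C3–C4 β-keto acyl unit can lose its thiolate to give an acylketene, so the five-membered ring closes as it does in the enzymatic chain release.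
- Stereochemistry: the single stereocentre, C5 (R), comes from D-leucine and is only carried through; the (E)-alkene comes from (E)-dodec-2-enoic acid; no step creates a stereocentre.

Key step: step 5

Remark: the target is drawn as its C4-enol, one of several rapidly interconverting tautomers of the 3-acetyl tetramic acid that count as one compound; 11 is drawn in its diketo form on the same basis.

**Route**

Step 1
Reactants: 1 N-Boc-D-leucine; 2 S-tert-butyl thioacetate
Product: 5 S-tert-butyl (R)-4-[(tert-butoxycarbonyl)amino]-6-methyl-3-oxoheptanethioate, via Boc-D-leucine imidazolide 3 (not isolated), via lithium thioacetate enolate 4 (not isolated)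
Conditions: 1 (dried azeotropically with toluene), 1,1'-carbonyldiimidazole (CDI, 1.1 equiv), THF, rt; this solution added to 2 (3.3 equiv) / LiN(SiMe3)2 (3.3 equiv), THF, −78 °C; AcOH quench at −78 °C
Reagents that add atoms: none
Why: Crossed Claisen condensation of an acyl imidazolide with a preformed lithium thioester enolate; the urethane-protected imidazolide cannot form an oxazolone and the product stays as its β-dicarbonyl enolate until the quench, so the D-leucine centre should be carried through unchanged.

Step 2
Reactants: 5 S-tert-butyl (R)-4-[(tert-butoxycarbonyl)amino]-6-methyl-3-oxoheptanethioate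
Product: 6 S-tert-butyl (R)-4-amino-6-methyl-3-oxoheptanethioate hydrochloride
Conditions: 4 M HCl in 1,4-dioxane, 0 °C to rt; evaporation, trituration with Et2O
Reagents that add atoms: hydrogen chloride, Cl
Why: Acidolytic Boc removal with anhydrous HCl should leave the tert-butyl thioester untouched and give the α-amino ketone as its hydrochloride, a form in which it can neither self-condense nor epimerise.

Step 3
Reactants: 7 (E)-dodec-2-enoic acid
Product: 8 (E)-dodec-2-enoyl chloride
Conditions: (COCl)2 (1.2 equiv), DMF (cat.), CH2Cl2, 0 °C to rt; evaporation, used crude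
Reagents that add atoms: oxalyl chloride, ClC(=O)C(=O)Cl
Why: Acid chloride formation with oxalyl chloride under DMF (Vilsmeier) catalysis runs without base, so the 2,3-double bond should stay conjugated and (E).

Step 4
Reactants: 6 S-tert-butyl (R)-4-amino-6-methyl-3-oxoheptanethioate hydrochloride; 8 (E)-dodec-2-enoyl chloride
Product: 9 S-tert-butyl (R)-4-[(E)-dodec-2-enamido]-6-methyl-3-oxoheptanethioate
Conditions: 8 (1.1 equiv), CH2Cl2 / sat. aq NaHCO3 (1:1), 0 °C, vigorous stirring
Reagents that add atoms: none
Why: Schotten–Baumann N-acylation in a two-phase system frees the amine only in the presence of the acid chloride, the weak aqueous base should neither form a vinylketene from the enoyl chloride nor enolise toward C4, and the hindered tert-butyl thioester resists aminolysis as long as no silver is present.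

Step 5
Reactants: 9 S-tert-butyl (R)-4-[(E)-dodec-2-enamido]-6-methyl-3-oxoheptanethioate
Product: 11 (R)-1-[(E)-dodec-2-enoyl]-5-isobutylpyrrolidine-2,4-dione, via acylketene 10 (not isolated)
Conditions: AgOCOCF3 (1.3 equiv), powdered 4 Å molecular sieves, THF (0.01 M), dark, 0 °C to rt; filtration through Celite
Reagents that add atoms: none
Why: Monovalent silver binds the thioester sulfur of 9, the enolised β-keto thioester expels AgSC(CH3)3 to leave acylketene 10, and the secondary amide N–H adds across the ketene C=O to form the N1–C2 bond. The closest known reaction type is the silver-trifluoroacetate-mediated acyl transfer from β-keto thioesters to nitrogen nucleophiles, including its intramolecular form in which a carbamate N–H closes an N-alkoxycarbonyl tetramic acid. The one ring, the pyrrolidine-2,4-dione, closes in a 5-exo-dig mode at the sp carbon of the ketene (5-exo-trig if the silver-bound thioester is attacked directly), and both paths lead to 11. No stereocentre is formed; the (R) centre at C5 is carried from D-leucine and should survive because the medium contains no base and enolisation runs toward the doubly activated C3 methylene, not toward C5. The step needs N- over O-attack of the amide and ring closure over dimerisation or hydration of the acylketene: O-attack would require a seven-membered ring, and high dilution with molecular sieves suppresses the bimolecular paths.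

Step 6
Reactants: 11 (R)-1-[(E)-dodec-2-enoyl]-5-isobutylpyrrolidine-2,4-dione
Product: 13 reutericyclin C [(R)-3-acetyl-1-[(E)-dodec-2-enoyl]-4-hydroxy-5-isobutyl-1,5-dihydro-2H-pyrrol-2-one], via enol acetate 12 (not isolated)
Conditions: AcCl (1.1 equiv), Et3N (2.2 equiv), CH2Cl2, 0 °C; then DMAP (0.2 equiv), 0 °C to rt; 1 M aq HCl wash
Reagents that add atoms: acetyl chloride, CC(=O)Cl
Why: O-Acylation of the tetramic acid enolate followed by DMAP-catalysed O-to-C acyl migration (through an N-acetylpyridinium enolate ion pair) should place the acetyl group on C3, and the product is held as its triethylammonium enolate, which shields C5 from epimerisation until the acidic work-up.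

**Compound list**

1 | N-Boc-D-leucine [(R)-2-[(tert-butoxycarbonyl)amino]-4-methylpentanoic acid] | CC(C)C[C@@H](NC(=O)OC(C)(C)C)C(=O)O | starting material
2 | S-tert-butyl thioacetate | CC(=O)SC(C)(C)C | starting material
3 | Boc-D-leucine imidazolide [tert-butyl (R)-[1-(1H-imidazol-1-yl)-4-methyl-1-oxopentan-2-yl]carbamate] | CC(C)C[C@@H](NC(=O)OC(C)(C)C)C(=O)n1ccnc1 | intermediate
4 | lithium enolate of S-tert-butyl thioacetate | [Li+].C=C([O-])SC(C)(C)C | intermediate
5 | S-tert-butyl (R)-4-[(tert-butoxycarbonyl)amino]-6-methyl-3-oxoheptanethioate | CC(C)C[C@@H](NC(=O)OC(C)(C)C)C(=O)CC(=O)SC(C)(C)C | intermediate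
6 | S-tert-butyl (R)-4-amino-6-methyl-3-oxoheptanethioate hydrochloride | CC(C)C[C@@H]([NH3+])C(=O)CC(=O)SC(C)(C)C.[Cl-] | intermediate
7 | (E)-dodec-2-enoic acid | CCCCCCCCC/C=C/C(=O)O | starting material
8 | (E)-dodec-2-enoyl chloride | CCCCCCCCC/C=C/C(=O)Cl | intermediate
9 | S-tert-butyl (R)-4-[(E)-dodec-2-enamido]-6-methyl-3-oxoheptanethioate | CCCCCCCCC/C=C/C(=O)N[C@H](CC(C)C)C(=O)CC(=O)SC(C)(C)C | intermediate
10 | acylketene, (R)-4-[(E)-dodec-2-enamido]-6-methyl-3-oxohept-1-en-1-one | CCCCCCCCC/C=C/C(=O)N[C@H](CC(C)C)C(=O)C=C=O | intermediate
11 | (R)-1-[(E)-dodec-2-enoyl]-5-isobutylpyrrolidine-2,4-dione | CCCCCCCCC/C=C/C(=O)N1C(=O)CC(=O)[C@H]1CC(C)C | intermediate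
12 | enol acetate, (R)-1-[(E)-dodec-2-enoyl]-2-isobutyl-5-oxo-2,5-dihydro-1H-pyrrol-3-yl acetate | CCCCCCCCC/C=C/C(=O)N1C(=O)C=C(OC(C)=O)[C@H]1CC(C)C | intermediate
13 | reutericyclin C, (R)-3-acetyl-1-[(E)-dodec-2-enoyl]-4-hydroxy-5-isobutyl-1,5-dihydro-2H-pyrrol-2-one | CCCCCCCCC/C=C/C(=O)N1C(=O)C(C(C)=O)=C(O)[C@H]1CC(C)C | target

**Step count**

Total: 6 steps. Longest linear sequence: 5 steps from N-Boc-D-leucine (steps 1, 2, 4, 5, 6); step 3 is a one-step side branch that prepares the acid chloride.

**Steps most likely to fail**

1. Step 5. The secondary amide N–H may capture the acylketene too slowly, so that dimerisation, hydration followed by decarboxylation, or acid-promoted epimerisation at C5 takes over. The fallback sets out from 5 and closes the same N1–C2 bond on the carbamate nitrogen, where the silver-promoted closure is established. AgOCOCF3 in THF should convert 5 into tert-butyl (R)-2-isobutyl-3,5-dioxopyrrolidine-1-carboxylate F1. Acetylation as in step 6 (AcCl, Et3N, then DMAP) should give tert-butyl (R)-4-acetyl-3-hydroxy-2-isobutyl-5-oxo-2,5-dihydro-1H-pyrrole-1-carboxylate F2. TFA in CH2Cl2 removes the Boc group to leave (R)-3-acetyl-5-isobutyltetramic acid F3. Its dianion (n-BuLi, 2 equiv, THF, −78 °C) is then N-acylated with 8, and the route is rejoined at 13.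

2. Step 6. The acyl migration may stall at the enol acetate, or DMAP and Et3N may cleave the exocyclic acyl group on N1 or epimerise C5 by deprotonating the enol acetate. The fallback sets out from 11 and acylates C3 directly under Lewis acid, with no base present. AcCl in BF3·OEt2 at 70 °C should give the difluoroboron chelate of reutericyclin C F4, and heating F4 in methanol releases the free tricarbonyl compound, which rejoins the route at 13.

3. Step 4. The liberated α-amino ketone may condense with itself or attack its own thioester before it is acylated, and the acid chloride may acylate the enol of the β-keto thioester. The fallback reverses the order so that a free amino ketone never exists. It sets out from 8, which acylates commercial D-leucine methyl ester hydrochloride F5 under the same two-phase conditions to give methyl N-[(E)-dodec-2-enoyl]-D-leucinate F6. A crossed Claisen condensation of F6 with an excess of lithium enolate 4 (THF, −78 to −40 °C; the amide is deprotonated first, which shields the α-centre) then leads back to the route at 9.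

**Further compounds**

F1 | step 5 | tert-butyl (R)-2-isobutyl-3,5-dioxopyrrolidine-1-carboxylate | CC(C)C[C@@H]1C(=O)CC(=O)N1C(=O)OC(C)(C)C
F2 | step 5 | tert-butyl (R)-4-acetyl-3-hydroxy-2-isobutyl-5-oxo-2,5-dihydro-1H-pyrrole-1-carboxylate | CC(C)C[C@@H]1C(O)=C(C(C)=O)C(=O)N1C(=O)OC(C)(C)C
F3 | step 5 | (R)-3-acetyl-5-isobutyltetramic acid, drawn as (R)-3-acetyl-4-hydroxy-5-isobutyl-1,5-dihydro-2H-pyrrol-2-one | CC(C)C[C@H]1NC(=O)C(C(C)=O)=C1O
F4 | step 6 | difluoroboron chelate of reutericyclin C (boron bound to the C4 oxygen and the acetyl oxygen) | CCCCCCCCC/C=C/C(=O)N1C(=O)C2=C(O[B-](F)(F)[O+]=C2C)[C@H]1CC(C)C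
F5 | step 4 | D-leucine methyl ester hydrochloride | CC(C)C[C@@H]([NH3+])C(=O)OC.[Cl-]
F6 | step 4 | methyl N-[(E)-dodec-2-enoyl]-D-leucinate | CCCCCCCCC/C=C/C(=O)N[C@H](CC(C)C)C(=O)OC
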